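## Retrosynthetic overview

- **Feature.** The strategy rests on the oxygens at C4, C5 and C6. The C4–C5 oxirane and the C6–O bond of butenolide ring B (O–C6–C7=C11–C12) together form a 2,3-epoxy alcohol. This array is the Payne isomer of a trans C5–C6 oxirane next to a C4 tertiary carbinol, and C6 stands cis to the C12 carbonyl on C7=C11.
- **End game.** The C8 senecioate and C13 acetate come from acylations. C2–C3 comes from diimide reduction of C2=C3, which is made by ring-closing metathesis of two vinyl oxiranes (ten-membered ring A).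
- **Key disconnection.** O–C5 and O–C12 are opened together to an acyclic epoxy enoate. Base-induced epoxide migration and lactonisation rebuild both bonds in one operation.
- **Precursor.** The epoxy carbinol derives from a methyl ketone (chelate-controlled vinyl Grignard addition), an E-enone (asymmetric nucleophilic epoxidation) and a β-formyl enoate (Wittig). The cis C12/C6 geometry comes from singlet-oxygen cleavage of a 2-silyl-3,4-disubstituted furan. C8 is set by catalytic asymmetric propargylation, and the cis C1–C10 oxirane by ynoate methylcupration and Sharpless epoxidation.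
- **Ring order.** Furan (temporary) → C1–C10 oxirane → C5–C6 oxirane → C4–C5 oxirane and ring B together → ring A.

Key step: step 18

Remark: germacrane numbering is used for all intermediates and TBS = tert-butyldimethylsilyl; the metathesis product is drawn as the Z alkene by assumption (either geometry converges on reduction), and the hemiacetal carbon of the hydroxybutenolide is an inconsequential epimer mixture.

## Route

Step 1
Reactants: 1 furan-3-ylmethanol
Product: 2 tert-butyl(furan-3-ylmethoxy)dimethylsilane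
Conditions: TBSCl, imidazole, DMF, rt
Reagents that add atoms: tert-butyldimethylsilyl chloride, CC(C)(C)[Si](C)(C)Cl
Why: Routine silyl ether formation on a primary alcohol, which also loads the silicon that step 2 moves onto carbon.

Step 2
Reactants: 2 tert-butyl(furan-3-ylmethoxy)dimethylsilane
Product: 4 [2-(tert-butyldimethylsilyl)furan-3-yl]methanol, via 2-lithiofuran 3 (not isolated)
Conditions: n-BuLi, HMPA, THF, −78 → 0 °C; then H2O
Reagents that add atoms: none
Why: Oxygen-assisted lithiation at furan C2 gives 3, whose carbanion takes the silyl group from oxygen in a 1,4 O-to-C shift (retro-Brook rearrangement) driven by the strong Li–O bond, so that the future C12 is marked by silicon.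

Step 3
Reactants: 4 [2-(tert-butyldimethylsilyl)furan-3-yl]methanol
Product: 6 5-(tert-butyldimethylsilyl)-4-(hydroxymethyl)furan-3-carbaldehyde, via dilithio species 5 (not isolated)
Conditions: n-BuLi (2.2 equiv), DME, 0 °C; DMF, −78 → 0 °C; then H2O
Reagents that add atoms: N,N-dimethylformamide, CN(C)C=O
Why: With C2 blocked, the lithium alkoxide steers the second lithiation to the neighbouring C4 (directed metalation, a known entry to 2,3,4-trisubstituted furans) and DMF formylates 5 to install C8.

Step 4
Reactants: 6 5-(tert-butyldimethylsilyl)-4-(hydroxymethyl)furan-3-carbaldehyde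
Product: 7 5-(tert-butyldimethylsilyl)-4-(tert-butyldimethylsilyloxymethyl)furan-3-carbaldehyde
Conditions: TBSCl, imidazole, DMF, rt
Reagents that add atoms: tert-butyldimethylsilyl chloride, CC(C)(C)[Si](C)(C)Cl
Why: Routine silylation that masks the C13 hydroxyl before the organometallic steps.

Step 5
Reactants: 7 5-(tert-butyldimethylsilyl)-4-(tert-butyldimethylsilyloxymethyl)furan-3-carbaldehyde; 8 allenylboronic acid pinacol ester
Product: 9 (1R)-1-[5-TBS-4-(TBS-oxymethyl)furan-3-yl]but-3-yn-1-ol (8R)
Conditions: (R)-TRIP phosphoric acid (10 mol %), 4 Å MS, toluene, −20 °C; aqueous work-up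
Reagents that add atoms: none
Why: Chiral phosphoric acid-catalysed propargylation with an allenylboronate runs through a closed six-membered SE2' transition state in which (R)-TRIP activates the boronate and is expected to expose the Re face of the aryl aldehyde, which sets 8R.

Step 6
Reactants: 9 (1R)-1-[5-TBS-4-(TBS-oxymethyl)furan-3-yl]but-3-yn-1-ol
Product: 10 TBS ether of 9 (8R)
Conditions: TBSOTf, 2,6-lutidine, CH2Cl2, −78 → 0 °C
Reagents that add atoms: tert-butyldimethylsilyl triflate, CC(C)(C)[Si](C)(C)OS(=O)(=O)C(F)(F)F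
Why: Silyl triflate with a hindered base silylates the crowded secondary carbinol without ionising it.

Step 7
Reactants: 10 TBS ether of 9
Product: 11 methyl (5R)-5-(TBS-oxy)-5-[5-TBS-4-(TBS-oxymethyl)furan-3-yl]pent-2-ynoate
Conditions: n-BuLi (1.05 equiv), THF, −78 °C; ClCO2Me
Reagents that add atoms: methyl chloroformate, COC(=O)Cl
Why: The terminal alkyne is far more acidic than the furan C–H, and C-acylation of its lithium acetylide with a chloroformate adds C2.

Step 8
Reactants: 11 methyl (5R)-pent-2-ynoate
Product: 12 methyl (2Z,5R)-5-(TBS-oxy)-3-methyl-5-[5-TBS-4-(TBS-oxymethyl)furan-3-yl]pent-2-enoate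
Conditions: Me2CuLi (from MeLi, CuI), THF, −78 °C; sat. aq NH4Cl at −78 °C
Reagents that add atoms: lithium dimethylcuprate, [Li+].C[Cu-]C
Why: Syn conjugate addition of a Gilman cuprate to an ynoate, with cold protonation of the alkenylcuprate, places methyl and H cis, so that C9 and C2 end up cis on C1=C10 (Z).

Step 9
Reactants: 12 methyl (2Z,5R)-enoate
Product: 13 (2Z,5R)-5-(TBS-oxy)-3-methyl-5-[5-TBS-4-(TBS-oxymethyl)furan-3-yl]pent-2-en-1-ol
Conditions: DIBAL-H (2.5 equiv), CH2Cl2, −78 °C; aq Rochelle salt
Reagents that add atoms: none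
Why: DIBAL-H reduces the enoate in 1,2-fashion to the allylic alcohol without changing the alkene geometry or touching the silyl groups.

Step 10
Reactants: 13 (2Z,5R)-allylic alcohol
Product: 14 [(2S,3R)-3-{(2R)-2-(TBS-oxy)-2-[5-TBS-4-(TBS-oxymethyl)furan-3-yl]ethyl}-3-methyloxiran-2-yl]methanol (1S,8R,10R)
Conditions: Ti(OiPr)4 (10 mol %), L-(+)-diethyl tartrate (12 mol %), t-BuOOH, 4 Å MS, CH2Cl2, −20 °C
Reagents that add atoms: tert-butyl hydroperoxide, CC(C)(C)OO
Why: In the Sharpless asymmetric epoxidation L-(+)-tartrate turns a Z-3-methyl allylic alcohol of the nerol type into the (2S,3R)-epoxy alcohol, which sets 1S and 10R under reagent control, keeps C2 and C9 cis by stereospecific syn oxygen transfer, and leaves alone a furan that has no free hydroxyl to direct the oxidant.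

Step 11
Reactants: 14 (1S,8R,10R)-epoxy alcohol
Product: 15 corresponding oxirane-2-carbaldehyde (same spatial arrangement; C1 is 1R by CIP here)
Conditions: Dess–Martin periodinane, NaHCO3, CH2Cl2, 0 °C → rt
Reagents that add atoms: none
Why: Buffered Dess–Martin oxidation gives the α,β-epoxy aldehyde under conditions that are neither basic nor acidic and that spare oxirane and furan.

Step 12
Reactants: 15 epoxy aldehyde
Product: 16 2-TBS-3-(TBS-oxymethyl)-4-[(1R)-1-(TBS-oxy)-2-{(2R,3S)-2-methyl-3-vinyloxiran-2-yl}ethyl]furan (1S,8R,10R)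
Conditions: Ph3PCH3Br, KHMDS, THF, −78 → 0 °C
Reagents that add atoms: methyltriphenylphosphonium bromide, C[P+](c1ccccc1)(c1ccccc1)c1ccccc1.[Br-]
Why: Wittig methylenation of an epoxy aldehyde is the standard way to a vinyl oxirane and does not touch C1.

Step 13
Reactants: 16 vinyl oxirane furan
Product: 19 5-hydroxybutenolide (1S,8R,10R; C6 epimers), via furan endoperoxide 17 (not isolated), via silyl ester aldehyde 18 (not isolated)
Conditions: O2, hν (visible), tetraphenylporphyrin (cat.), CH2Cl2, −78 °C; then H2O–THF, 0 °C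
Reagents that add atoms: dioxygen, O=O
Why: Silyl-directed furan photooxygenation proceeds by [4+2] addition of singlet oxygen to give 17, migration of silicon from C12 to peroxide oxygen to give 18, and hydrolysis, which leaves the carbonyl only at the former silyl carbon and thereby fixes C12 and C6 cis on C7=C11, while the monosubstituted vinyl group is inert to singlet oxygen.

Step 14
Reactants: 19 5-hydroxybutenolide
Product: 20 methyl β-formyl enoate (C12 cis to C6 on C7=C11; 1S,8R,10R)
Conditions: MeI, K2CO3, DMF, 0 °C → rt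
Reagents that add atoms: iodomethane, CI
Why: Under carbonate the pseudo-acid exists as the ring-opened carboxylate, whose SN2 O-alkylation gives the normal methyl ester and frees the C6 aldehyde, as is known for 2-formylbenzoic acid.

Step 15
Reactants: 20 methyl β-formyl enoate; 21 1-(triphenylphosphoranylidene)propan-2-one
Product: 22 (5E)-enone (C4 methyl ketone; C12 cis to C6; 1S,8R,10R)
Conditions: toluene, 40 °C
Reagents that add atoms: none
Why: Wittig olefination with a stabilised acyl ylide gives the E-enone under neutral conditions that leave the tetrasubstituted alkene geometry alone.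

Step 16
Reactants: 22 (5E)-enone
Product: 23 trans-(5S,6R)-epoxy ketone (1S,8R,10R)
Conditions: La(OiPr)3, (R)-BINOL, Ph3AsO (10 mol % each), t-BuOOH (decane), 4 Å MS, THF, rt
Reagents that add atoms: tert-butyl hydroperoxide, CC(C)(C)OO
Why: Weitz–Scheffer-type nucleophilic epoxidation under lanthanum–BINOL–arsine oxide catalysis attacks the ketone-activated disubstituted C5=C6 bond rather than the hindered tetrasubstituted C7=C11, keeps the trans geometry, and with (R)-BINOL gives the (αS,βR) epoxy ketone, that is 5S,6R.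

Step 17
Reactants: 23 trans-(5S,6R)-epoxy ketone; 24 vinylmagnesium bromide
Product: 25 (4S,5S,6R)-epoxy carbinol: trans C5–C6 epoxy enoate with C4 tertiary alcohol, TBS ethers at C8 and C13 (1S,8R,10R)
Conditions: 24 (1.0 M in THF, 1.2 equiv), CH2Cl2, −78 °C; sat. aq NH4Cl at −78 °C
Reagents that add atoms: none
Why: In this Cram-chelate Grignard addition to an α,β-epoxy ketone, magnesium ties the carbonyl oxygen to the oxirane oxygen and vinyl enters from the face flanked by C5–H and away from C6, which gives the erythro 4S carbinol, while the hindered tetrasubstituted enoate does not react at −78 °C.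

Step 18
Reactants: 25 (4S,5S,6R)-epoxy carbinol
Product: 28 (4S,5R,6R)-butenolide bearing the cis C4–C5 vinyl oxirane plus the C1–C10 vinyl oxirane (1S,8R,10R), via C4 sodium alkoxide 26 (not isolated), via C6 sodium alkoxide 27 (not isolated)
Conditions: NaHMDS (1.0 equiv), THF (5 mM), −78 → −20 °C; AcOH at −78 °C
Reagents that add atoms: none
Why: NaHMDS converts the C4 carbinol into alkoxide 26, which displaces the oxirane oxygen at C5 from the rear (Payne rearrangement, 3-exo-tet), closing the C4–C5 oxirane and freeing the C6 alkoxide 27. Because C6 and C12 are cis on C7=C11, 27 acylates on the ester at once (5-exo-trig addition–elimination with loss of methoxide) and closes ring B, so the reversible epoxide migration is drained in one direction; the closest known reaction type is a Payne rearrangement whose liberated alkoxide is trapped in situ. C5 is the only centre that changes: the stereospecific SN2 step inverts it from 5S to 5R, C4 and C6 keep their C–O bonds, and the erythro 4S,5S arrangement of 25 therefore places C3 and C6 cis on the new oxirane. Site selectivity lies in the substrate, since attack of O4 at C6 would need an oxetane, direct acylation of O4 on C12 would need a seven-membered lactone spanning a trans oxirane, and the C1–C10 oxirane has no neighbouring nucleophile. The step also needs the cascade to finish before C6–H of 28 is removed (which would reopen the new oxirane by E1cB elimination); this is served by one equivalent of base, high dilution that slows bimolecular proton transfer relative to the unimolecular cascade, the low solubility of NaOMe in THF, and a cold acetic acid quench.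

Step 19
Reactants: 28 (4S,5R,6R)-butenolide
Product: 29 ten-membered 2,3-alkene (ring A closed; 1S,4S,5R,6R,8R,10R; bis-TBS ether)
Conditions: second-generation Hoveyda–Grubbs catalyst (10 mol %, in portions), 1,4-benzoquinone (20 mol %), toluene (0.5 mM), 80 °C
Reagents that add atoms: none
Why: In this ring-closing metathesis to a ten-membered carbocycle the carbene should load at the less hindered C1 vinyl group and close onto the C4 vinyl group, helped by the two cis-oxiranes and the butenolide-bound C6–C7–C8 corner that fold the chain, with high dilution against oligomerisation and loss of ethylene as driving force.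

Step 20
Reactants: 29 ten-membered 2,3-alkene
Product: 30 2,3-dihydro compound (bis-TBS ether of the germacranolide diol)
Conditions: 2-nitrobenzenesulfonyl hydrazide, Et3N, CH2Cl2, rt
Reagents that add atoms: none
Why: Diimide reduction transfers H2 in a concerted syn fashion to the unpolarised disubstituted C2=C3 bond only, leaves the tetrasubstituted electron-poor C7=C11 alone and, unlike metal-catalysed hydrogenation, cannot hydrogenolyse the allylic C–O bonds.

Step 21
Reactants: 30 bis-TBS ether
Product: 31 C8,C13-diol (1S,4S,5R,6R,8R,10R)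
Conditions: HF·pyridine, pyridine, THF, 0 °C → rt
Reagents that add atoms: none
Why: Pyridine-buffered fluoride desilylation removes both TBS ethers without the basicity that would endanger C6–H and without enough acidity to open the now non-allylic oxiranes.

Step 22
Reactants: 31 C8,C13-diol
Product: 32 C13 monoacetate
Conditions: Ac2O (1.05 equiv), 2,4,6-collidine, CH2Cl2, −20 → 0 °C
Reagents that add atoms: acetic anhydride, CC(=O)OC(C)=O
Why: Kinetically selective acylation, in which the primary allylic C13 hydroxyl reacts well before the hindered secondary C8 hydroxyl under a weak base.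

Step 23
Reactants: 32 C13 monoacetate; 33 3-methylbut-2-enoic acid
Product: 34 CNP0228323.1 (1S,4S,5R,6R,8R,10R)
Conditions: DCC, DMAP (cat.), CH2Cl2, 0 °C → rt
Reagents that add atoms: none
Why: Steglich esterification acylates the C8 alcohol with retention and, by avoiding acid chloride with amine, avoids the vinylketene path that would deconjugate the senecioate.

## Compound list

| No. | Name | SMILES | Role |
|---|---|---|---|
| 1 | furan-3-ylmethanol | OCc1ccoc1 | starting material |
| 2 | tert-butyl(furan-3-ylmethoxy)dimethylsilane | CC(C)(C)[Si](C)(C)OCc1ccoc1 | intermediate |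
| 3 | 2-lithio-3-(TBS-oxymethyl)furan | [Li]c1occc1CO[Si](C)(C)C(C)(C)C | intermediate |
| 4 | [2-(tert-butyldimethylsilyl)furan-3-yl]methanol | OCc1ccoc1[Si](C)(C)C(C)(C)C | intermediate |
| 5 | C4,O-dilithio derivative of 4 | [Li]OCc1c([Li])coc1[Si](C)(C)C(C)(C)C | intermediate |
| 6 | 5-TBS-4-(hydroxymethyl)furan-3-carbaldehyde | OCc1c(C=O)coc1[Si](C)(C)C(C)(C)C | intermediate |
| 7 | 5-TBS-4-(TBS-oxymethyl)furan-3-carbaldehyde | CC(C)(C)[Si](C)(C)OCc1c(C=O)coc1[Si](C)(C)C(C)(C)C | intermediate |
| 8 | allenylboronic acid pinacol ester | C=C=CB1OC(C)(C)C(C)(C)O1 | starting material |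
| 9 | (8R)-homopropargylic alcohol | C#CC[C@@H](O)c1coc([Si](C)(C)C(C)(C)C)c1CO[Si](C)(C)C(C)(C)C | intermediate |
| 10 | (8R)-TBS ether, terminal alkyne | C#CC[C@@H](O[Si](C)(C)C(C)(C)C)c1coc([Si](C)(C)C(C)(C)C)c1CO[Si](C)(C)C(C)(C)C | intermediate |
| 11 | (8R)-ynoate | COC(=O)C#CC[C@@H](O[Si](C)(C)C(C)(C)C)c1coc([Si](C)(C)C(C)(C)C)c1CO[Si](C)(C)C(C)(C)C | intermediate |
| 12 | (Z,8R)-β-methyl enoate | COC(=O)/C=C(/C)C[C@@H](O[Si](C)(C)C(C)(C)C)c1coc([Si](C)(C)C(C)(C)C)c1CO[Si](C)(C)C(C)(C)C | intermediate |
| 13 | (Z,8R)-allylic alcohol | OC/C=C(/C)C[C@@H](O[Si](C)(C)C(C)(C)C)c1coc([Si](C)(C)C(C)(C)C)c1CO[Si](C)(C)C(C)(C)C | intermediate |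
| 14 | (1S,8R,10R)-epoxy alcohol | OC[C@@H]1O[C@]1(C)C[C@@H](O[Si](C)(C)C(C)(C)C)c1coc([Si](C)(C)C(C)(C)C)c1CO[Si](C)(C)C(C)(C)C | intermediate |
| 15 | epoxy aldehyde | O=C[C@@H]1O[C@]1(C)C[C@@H](O[Si](C)(C)C(C)(C)C)c1coc([Si](C)(C)C(C)(C)C)c1CO[Si](C)(C)C(C)(C)C | intermediate |
| 16 | (1S,8R,10R)-vinyl oxirane furan | C=C[C@@H]1O[C@]1(C)C[C@@H](O[Si](C)(C)C(C)(C)C)c1coc([Si](C)(C)C(C)(C)C)c1CO[Si](C)(C)C(C)(C)C | intermediate |
| 17 | furan endoperoxide | C=C[C@@H]1O[C@]1(C)C[C@@H](O[Si](C)(C)C(C)(C)C)C1=C(CO[Si](C)(C)C(C)(C)C)C2([Si](C)(C)C(C)(C)C)OOC1O2 | intermediate |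
| 18 | TBS ester of the β-formyl enoic acid | CC(C)(C)[Si](C)(C)OC(=O)/C(CO[Si](C)(C)C(C)(C)C)=C(\C=O)[C@H](O[Si](C)(C)C(C)(C)C)C[C@@]1(C)O[C@H]1C=C | intermediate |
| 19 | 5-hydroxybutenolide (C6 epimers) | C=C[C@@H]1O[C@]1(C)C[C@@H](O[Si](C)(C)C(C)(C)C)C1=C(CO[Si](C)(C)C(C)(C)C)C(=O)OC1O | intermediate |
| 20 | methyl β-formyl enoate | COC(=O)/C(CO[Si](C)(C)C(C)(C)C)=C(\C=O)[C@H](O[Si](C)(C)C(C)(C)C)C[C@@]1(C)O[C@H]1C=C | intermediate |
| 21 | 1-(triphenylphosphoranylidene)propan-2-one | CC(=O)C=P(c1ccccc1)(c1ccccc1)c1ccccc1 | starting material |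
| 22 | (5E)-enone | COC(=O)/C(CO[Si](C)(C)C(C)(C)C)=C(\C=C\C(C)=O)[C@H](O[Si](C)(C)C(C)(C)C)C[C@@]1(C)O[C@H]1C=C | intermediate |
| 23 | trans-(5S,6R)-epoxy ketone | COC(=O)/C(CO[Si](C)(C)C(C)(C)C)=C(\[C@H]1O[C@@H]1C(C)=O)[C@H](O[Si](C)(C)C(C)(C)C)C[C@@]1(C)O[C@H]1C=C | intermediate |
| 24 | vinylmagnesium bromide | C=C[Mg]Br | starting material |
| 25 | (4S,5S,6R)-epoxy carbinol (key-step precursor) | COC(=O)/C(CO[Si](C)(C)C(C)(C)C)=C(\[C@H]1O[C@@H]1[C@@](C)(O)C=C)[C@H](O[Si](C)(C)C(C)(C)C)C[C@@]1(C)O[C@H]1C=C | intermediate |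
| 26 | C4 sodium alkoxide of 25 | COC(=O)/C(CO[Si](C)(C)C(C)(C)C)=C(\[C@H]1O[C@@H]1[C@@](C)([O-])C=C)[C@H](O[Si](C)(C)C(C)(C)C)C[C@@]1(C)O[C@H]1C=C.[Na+] | intermediate |
| 27 | C6 sodium alkoxide (Payne isomer) | COC(=O)/C(CO[Si](C)(C)C(C)(C)C)=C(\[C@@H]([O-])[C@H]1O[C@@]1(C)C=C)[C@H](O[Si](C)(C)C(C)(C)C)C[C@@]1(C)O[C@H]1C=C.[Na+] | intermediate |
| 28 | (4S,5R,6R)-butenolide, bis(vinyl oxirane) (key-step product) | CC(C)(C)[Si](C)(C)OCC1=C([C@@H](C[C@@]2(C)O[C@H]2C=C)O[Si](C)(C)C(C)(C)C)[C@@H](OC1=O)[C@H]2O[C@@]2(C)C=C | intermediate |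
| 29 | ten-membered 2,3-alkene | CC(C)(C)[Si](C)(C)OCC1=C2[C@@H](OC1=O)[C@H]1O[C@@]1(C)/C=C\[C@@H]1O[C@]1(C)C[C@H]2O[Si](C)(C)C(C)(C)C | intermediate |
| 30 | saturated bis-TBS ether | CC(C)(C)[Si](C)(C)OCC1=C2[C@@H](OC1=O)[C@H]1O[C@@]1(C)CC[C@@H]1O[C@]1(C)C[C@H]2O[Si](C)(C)C(C)(C)C | intermediate |
| 31 | C8,C13-diol | OCC1=C2[C@@H](OC1=O)[C@H]1O[C@@]1(C)CC[C@@H]1O[C@]1(C)C[C@H]2O | intermediate |
| 32 | C13 monoacetate | CC(=O)OCC1=C2[C@@H](OC1=O)[C@H]1O[C@@]1(C)CC[C@@H]1O[C@]1(C)C[C@H]2O | intermediate |
| 33 | 3-methylbut-2-enoic acid | CC(C)=CC(=O)O | starting material |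
| 34 | CNP0228323.1 | CC(=O)OCC1=C2[C@@H](OC1=O)[C@H]1O[C@@]1(C)CC[C@@H]1O[C@]1(C)C[C@H]2OC(=O)C=C(C)C | target |

## Step count and risks

Total step count: 23. Longest linear sequence: 23 steps (1 → 34).

Steps most likely to fail:

**1. Step 18.**
- What may go wrong: methoxide or unreacted 26 may remove the C6 proton of freshly formed 28, and eliminative opening of the new oxirane may then outrun the cascade. The epoxide migration may also stall at the temperatures that 28 tolerates.
- Fallback (from 25, back at 28): the lactone is kept away from base altogether.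
  - The methyl ester of 25 is cleaved under near-neutral conditions (Me3SnOH, 1,2-dichloroethane, 70 °C) to the epoxy carbinol acid F1.
  - As its carboxylate, which cannot be acylated, this acid is equilibrated under classical aqueous Payne conditions (0.5 M NaOH, t-BuOH–H2O, rt) to the 4,5-epoxy-6-hydroxy acid F2, which should be favoured as the trisubstituted oxirane.
  - Acidification to about pH 4 at 0 °C lets only the hydroxy acid lactonise to 28. Unrearranged acid is recovered and resubmitted.

**2. Step 19.**
- What may go wrong: intermolecular metathesis through the unhindered C1 vinyl group may outpace closure onto the vinyl group at the quaternary C4, which would lead to oligomerisation.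
- Fallback (from 23, back at 29): relay ring-closing metathesis, which delivers ruthenium to C3 intramolecularly.
  - Commercial hept-1-en-6-yne is converted by hydrozirconation–iodination (Cp2Zr(H)Cl, then I2) into (E)-1-iodohepta-1,6-diene F3.
  - I/Li exchange (t-BuLi) and MgBr2·OEt2 give (E)-hepta-1,6-dien-1-ylmagnesium bromide F4.
  - Chelate-controlled addition to 23 as in step 17 gives the relay epoxy carbinol F5, and the conditions of step 18 give the relay butenolide F6.
  - The catalyst enters at the terminal alkene of the tether, expels cyclopentene, and the resulting C3 carbene closes on the C1 vinyl group to 29.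

**3. Step 16.**
- What may go wrong: peroxide addition to the twisted, hindered dienone may be slow, or facial selectivity may be poor if the catalyst is mismatched with C8.
- Fallback (from 22, back at 23): the oxirane is set by allylic-alcohol-directed chemistry.
  - Corey–Bakshi–Shibata reduction ((S)-Me-CBS, catecholborane, toluene, −78 °C) gives the (4R)-allylic alcohol F7.
  - Sharpless epoxidation with D-(−)-diisopropyl tartrate (matched pair, Ti(OiPr)4, t-BuOOH, −20 °C) gives the erythro epoxy alcohol F8, with the oxirane configured as in 23.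
  - Dess–Martin oxidation returns 23.

Further compounds
F1 | step 18 | (4S,5S,6R)-epoxy carbinol acid (free acid of 25) | OC(=O)/C(CO[Si](C)(C)C(C)(C)C)=C(\[C@H]1O[C@@H]1[C@@](C)(O)C=C)[C@H](O[Si](C)(C)C(C)(C)C)C[C@@]1(C)O[C@H]1C=C
F2 | step 18 | (4S,5R,6R)-4,5-epoxy-6-hydroxy acid (Payne isomer; sodium salt in the flask) | OC(=O)/C(CO[Si](C)(C)C(C)(C)C)=C(\[C@@H](O)[C@H]1O[C@@]1(C)C=C)[C@H](O[Si](C)(C)C(C)(C)C)C[C@@]1(C)O[C@H]1C=C
F3 | step 19 | (E)-1-iodohepta-1,6-diene | C=CCCC/C=C/I
F4 | step 19 | (E)-hepta-1,6-dien-1-ylmagnesium bromide | C=CCCC/C=C/[Mg]Br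
F5 | step 19 | relay epoxy carbinol (heptadienyl analogue of 25) | COC(=O)/C(CO[Si](C)(C)C(C)(C)C)=C(\[C@H]1O[C@@H]1[C@@](C)(O)/C=C/CCCC=C)[C@H](O[Si](C)(C)C(C)(C)C)C[C@@]1(C)O[C@H]1C=C
F6 | step 19 | relay butenolide (heptadienyl analogue of 28) | CC(C)(C)[Si](C)(C)OCC1=C([C@@H](C[C@@]2(C)O[C@H]2C=C)O[Si](C)(C)C(C)(C)C)[C@@H](OC1=O)[C@H]2O[C@@]2(C)/C=C/CCCC=C
F7 | step 16 | (4R)-allylic alcohol | COC(=O)/C(CO[Si](C)(C)C(C)(C)C)=C(\C=C\[C@@H](C)O)[C@H](O[Si](C)(C)C(C)(C)C)C[C@@]1(C)O[C@H]1C=C
F8 | step 16 | erythro (4R)-epoxy alcohol, oxirane as in 23 | COC(=O)/C(CO[Si](C)(C)C(C)(C)C)=C(\[C@H]1O[C@@H]1[C@@H](C)O)[C@H](O[Si](C)(C)C(C)(C)C)C[C@@]1(C)O[C@H]1C=C
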